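**Retrosynthetic overview**

1. Target ⇐ global acetylation of dihydroxy acid 15 ⇐ thiolate demethylation of methyl ether/methyl ester 14.
2. C1 stereocentre with its CH2O group ⇐ catalyst-controlled anti-Markovnikov hydroboration of exocyclic alkene 12 ⇐ 8-oxygenated 1-tetralone 10.
3. Key step: the benzene ring is made last, by annulating the four carbons C5–C8 of dimethyl itaconate onto the enone C=C of 4 (vinylogous Mukaiyama–Michael addition, Dieckmann closure, dehydrogenation). This fixes the arene substitution pattern without any arene substitution chemistry.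
4. Enone 4 ⇐ amine-catalysed Michael addition of (S)-citronellal (brings C11 and the prenyl end) to methyl vinyl ketone (sets C4), then aldol condensation.
5. Ring order: saturated six-membered ring first (step 2), aromatic ring second (steps 4 and 5).

Assumption: carbons are numbered as in the tetralin core of the target (C1 bears CH2OAc, C4 the side chain, C4a/C8a the ring fusion, C6 the CO2H, C8 the OAc, C11 the side-chain CH); the sense of induction of the cobalt ligand in step 8 is taken from α-alkylstyrene precedent, and the ligand antipode would be used if the first run gave the C1 epimer.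

**Route**

Step 1
Reactants: 1 (S)-citronellal; 2 methyl vinyl ketone
Product: 3 (2S,3S)-3,7-dimethyl-2-(3-oxobutyl)oct-6-enal
Conditions: (S)-2-[methoxy(diphenyl)methyl]pyrrolidine (5 mol%), ethyl 3,4-dihydroxybenzoate (20 mol%), neat, 4 °C
Reagents that add atoms: none
Why: Enamine-catalysed Michael addition in which the diphenyl(methoxy)methyl group of the (S)-amine shields one face of the E-enamine, so the enone adds to the other face and sets C4 (2S in 3) under catalyst control, while C11 comes unchanged from (S)-citronellal.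

Step 2
Reactants: 3 (2S,3S)-3,7-dimethyl-2-(3-oxobutyl)oct-6-enal
Product: 4 (4S)-4-[(2S)-6-methylhept-5-en-2-yl]cyclohex-2-en-1-one
Conditions: KOH aq. (0.1 equiv), nBu4NOH (5 mol%), THF/Et2O, reflux
Reagents that add atoms: none
Why: Intramolecular aldol condensation (second half of a Robinson-type annulation) in which the methyl ketone enolate closes on the aldehyde and water is lost; cyclisation is faster than enolisation of the aldehyde, so C4 is kept and no new stereocentre forms.

Step 3
Reactants: 5 dimethyl itaconate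
Product: 6 methyl 4-methoxy-2-methylidene-4-[(trimethylsilyl)oxy]but-3-enoate (E/Z mixture at the ketene acetal)
Conditions: LiN(SiMe3)2, Me3SiCl, THF, −78 °C (internal quench)
Reagents that add atoms: chlorotrimethylsilane, C[Si](C)(C)Cl
Why: Silyl ketene acetal formation: the CH2 of itaconate is both allylic and alpha to an ester, so a non-nucleophilic amide removes it cleanly and the dienolate is O-silylated at once, before it can add to unreacted itaconate.

Step 4
Reactants: 4 (4S)-4-[(2S)-6-methylhept-5-en-2-yl]cyclohex-2-en-1-one; 6 methyl 4-methoxy-2-methylidene-4-[(trimethylsilyl)oxy]but-3-enoate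
Product: 8 dimethyl (2E)-2-{[(1R,2S)-2-[(2S)-6-methylhept-5-en-2-yl]-5-oxocyclohexyl]methyl}but-2-enedioate, via silyl enol ether 7 (not isolated)
Conditions: Me3SiOTf (10 mol%), CH2Cl2, −78 °C; then 1 M HCl, THF, 0 °C
Reagents that add atoms: none
Why: Proposed new method: the terminal CH2 of silyl dienolate 6 (its vinylogous and least hindered carbon) adds to the activated enone at the beta carbon anti to the C4 side chain while the silyl group passes to the enone oxygen, the closest known reactions being vinylogous Mukaiyama–Michael additions of crotonate-derived silyl dienolates and of 1-methoxy-1,3-bis(silyloxy)butadiene to enones; the new ring CH is trans to the side chain but is lost on aromatisation, and the E alkene (C5 cis to the terminal ester) is the thermodynamic geometry.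

Step 5
Reactants: 8 dimethyl (2E)-2-{[(1R,2S)-2-[(2S)-6-methylhept-5-en-2-yl]-5-oxocyclohexyl]methyl}but-2-enedioate
Product: 10 methyl (8S)-4-hydroxy-8-[(2S)-6-methylhept-5-en-2-yl]-5-oxo-5,6,7,8-tetrahydronaphthalene-2-carboxylate, via diketone enol 9 (not isolated)
Conditions: KOtBu (2.2 equiv), THF, 0 °C to rt; AcOH; then 2,3-dichloro-5,6-dicyano-1,4-benzoquinone (DDQ, 1.1 equiv), 1,4-dioxane, rt
Reagents that add atoms: none
Why: Proposed new method: the ketone enolate at C8a acylates on the terminal ester in a 6-exo Dieckmann closure made irreversible by deprotonation of the vinylogous 1,3-diketone 9 (competing 5-exo Michael and aldol adducts are reversible, and any Z alkene equilibrates through the C5 anion), and DDQ then removes the hydrogens at C4a and C5 of this dihydrophenol, the closest known reactions being the Staunton–Weinreb annulation of o-toluate anions with cyclohexenones and the DDQ aromatisation of dihydroarenes; only the C4a centre is destroyed.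

Step 6
Reactants: 10 methyl (8S)-4-hydroxy-8-[(2S)-6-methylhept-5-en-2-yl]-5-oxo-5,6,7,8-tetrahydronaphthalene-2-carboxylate
Product: 11 methyl (8S)-4-methoxy-8-[(2S)-6-methylhept-5-en-2-yl]-5-oxo-5,6,7,8-tetrahydronaphthalene-2-carboxylate
Conditions: MeI, K2CO3, DMF, 40 °C
Reagents that add atoms: iodomethane, CI
Why: Williamson O-methylation of the chelated peri phenol, which frees the ketone for olefination; K2CO3 is too weak to enolise the ketone, so there is no C-alkylation and no stereocentre is touched.

Step 7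
Reactants: 11 methyl (8S)-4-methoxy-8-[(2S)-6-methylhept-5-en-2-yl]-5-oxo-5,6,7,8-tetrahydronaphthalene-2-carboxylate
Product: 12 methyl (8S)-4-methoxy-5-methylidene-8-[(2S)-6-methylhept-5-en-2-yl]-5,6,7,8-tetrahydronaphthalene-2-carboxylate
Conditions: Ph3PCH3Br, KOtBu, THF, 0 °C to reflux
Reagents that add atoms: methyltriphenylphosphonium bromide, C[P+](c1ccccc1)(c1ccccc1)c1ccccc1.[Br-]
Why: Wittig methylenation, which tolerates the aryl ester and needs only the ketone; reversible enolisation at C2 does not affect C4, and no stereocentre is formed.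

Step 8
Reactants: 12 methyl (8S)-4-methoxy-5-methylidene-8-[(2S)-6-methylhept-5-en-2-yl]-5,6,7,8-tetrahydronaphthalene-2-carboxylate
Product: 14 methyl (5R,8S)-5-(hydroxymethyl)-4-methoxy-8-[(2S)-6-methylhept-5-en-2-yl]-5,6,7,8-tetrahydronaphthalene-2-carboxylate, via pinacol boronate 13 (not isolated)
Conditions: CoCl2[(S)-iPr-IPO] (2 mol%; IPO = 2-[1-(2,6-diisopropylphenylimino)ethyl]-6-[(4S)-4-isopropyl-4,5-dihydro-1,3-oxazol-2-yl]pyridine), NaBHEt3 (4 mol%), pinacolborane, THF, rt; then NaOH, H2O2, 0 °C
Reagents that add atoms: pinacolborane, CC1(C)OBOC1(C)C; hydrogen peroxide, OO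
Why: Cobalt-hydride-catalysed enantioselective anti-Markovnikov hydroboration of a 1,1-disubstituted aryl alkene followed by oxidation with retention: the chiral ligand decides the face of C1 that receives hydrogen (giving 5R, the 1,4-trans isomer) and overrides the weak bias of the remote C4 centre, while the trisubstituted side-chain alkene does not react.

Step 9
Reactants: 14 methyl (5R,8S)-5-(hydroxymethyl)-4-methoxy-8-[(2S)-6-methylhept-5-en-2-yl]-5,6,7,8-tetrahydronaphthalene-2-carboxylate
Product: 15 (5R,8S)-4-hydroxy-5-(hydroxymethyl)-8-[(2S)-6-methylhept-5-en-2-yl]-5,6,7,8-tetrahydronaphthalene-2-carboxylic acid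
Conditions: NaSEt (6 equiv), DMF, 120 °C; then 1 M HCl
Reagents that add atoms: none
Why: SN2 demethylation by thiolate cleaves the aryl methyl ether and the methyl ester in one operation; the thiolate is not basic enough to epimerise the benzylic centres and does not touch the alkene.

Step 10
Reactants: 15 (5R,8S)-4-hydroxy-5-(hydroxymethyl)-8-[(2S)-6-methylhept-5-en-2-yl]-5,6,7,8-tetrahydronaphthalene-2-carboxylic acid
Product: 17 (5R,8S)-4-acetoxy-5-(acetoxymethyl)-8-[(2S)-6-methylhept-5-en-2-yl]-5,6,7,8-tetrahydronaphthalene-2-carboxylic acid (target), via mixed anhydride 16 (not isolated)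
Conditions: Ac2O, pyridine, 4-(dimethylamino)pyridine (cat.), rt; then H2O/THF
Reagents that add atoms: acetic anhydride, CC(=O)OC(C)=O
Why: Acyl-transfer acetylation of the phenol and the primary alcohol; the carboxylic acid forms a mixed anhydride that is hydrolysed back to the acid on aqueous work-up, as in the acetylation of salicylic acid.

**Compound list**

1 | (S)-citronellal, (3S)-3,7-dimethyloct-6-enal | O=CC[C@@H](C)CCC=C(C)C | starting material
2 | methyl vinyl ketone, but-3-en-2-one | CC(=O)C=C | starting material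
3 | (2S,3S)-3,7-dimethyl-2-(3-oxobutyl)oct-6-enal | O=C[C@@H](CCC(C)=O)[C@@H](C)CCC=C(C)C | intermediate
4 | (4S)-4-[(2S)-6-methylhept-5-en-2-yl]cyclohex-2-en-1-one | O=C1C=C[C@H]([C@@H](C)CCC=C(C)C)CC1 | intermediate
5 | dimethyl itaconate, dimethyl 2-methylidenebutanedioate | C=C(CC(=O)OC)C(=O)OC | starting material
6 | methyl 4-methoxy-2-methylidene-4-[(trimethylsilyl)oxy]but-3-enoate (E/Z mixture at the ketene acetal) | C=C(C(=O)OC)C=C(OC)O[Si](C)(C)C | intermediate
7 | dimethyl (2E)-2-{[(1S,6S)-6-[(2S)-6-methylhept-5-en-2-yl]-3-[(trimethylsilyl)oxy]cyclohex-2-en-1-yl]methyl}but-2-enedioate (not isolated) | C[Si](C)(C)OC1=C[C@@H](C/C(C(=O)OC)=C\C(=O)OC)[C@H]([C@@H](C)CCC=C(C)C)CC1 | intermediate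
8 | dimethyl (2E)-2-{[(1R,2S)-2-[(2S)-6-methylhept-5-en-2-yl]-5-oxocyclohexyl]methyl}but-2-enedioate (E isomer given; any Z isomer converges in step 5) | O=C1C[C@@H](C/C(C(=O)OC)=C\C(=O)OC)[C@H]([C@@H](C)CCC=C(C)C)CC1 | intermediate
9 | methyl (8S,8aS)-5-hydroxy-8-[(2S)-6-methylhept-5-en-2-yl]-4-oxo-1,4,6,7,8,8a-hexahydronaphthalene-2-carboxylate (enol form of the Dieckmann diketone; not isolated) | OC1=C2C(=O)C=C(C(=O)OC)C[C@H]2[C@H]([C@@H](C)CCC=C(C)C)CC1 | intermediate
10 | methyl (8S)-4-hydroxy-8-[(2S)-6-methylhept-5-en-2-yl]-5-oxo-5,6,7,8-tetrahydronaphthalene-2-carboxylate | O=C1CC[C@@H]([C@@H](C)CCC=C(C)C)c2cc(C(=O)OC)cc(O)c21 | intermediate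
11 | methyl (8S)-4-methoxy-8-[(2S)-6-methylhept-5-en-2-yl]-5-oxo-5,6,7,8-tetrahydronaphthalene-2-carboxylate | O=C1CC[C@@H]([C@@H](C)CCC=C(C)C)c2cc(C(=O)OC)cc(OC)c21 | intermediate
12 | methyl (8S)-4-methoxy-5-methylidene-8-[(2S)-6-methylhept-5-en-2-yl]-5,6,7,8-tetrahydronaphthalene-2-carboxylate | C=C1CC[C@@H]([C@@H](C)CCC=C(C)C)c2cc(C(=O)OC)cc(OC)c21 | intermediate
13 | methyl (5R,8S)-4-methoxy-8-[(2S)-6-methylhept-5-en-2-yl]-5-[(4,4,5,5-tetramethyl-1,3,2-dioxaborolan-2-yl)methyl]-5,6,7,8-tetrahydronaphthalene-2-carboxylate (not isolated) | CC1(C)OB(C[C@@H]2CC[C@@H]([C@@H](C)CCC=C(C)C)c3cc(C(=O)OC)cc(OC)c32)OC1(C)C | intermediate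
14 | methyl (5R,8S)-5-(hydroxymethyl)-4-methoxy-8-[(2S)-6-methylhept-5-en-2-yl]-5,6,7,8-tetrahydronaphthalene-2-carboxylate | OC[C@@H]1CC[C@@H]([C@@H](C)CCC=C(C)C)c2cc(C(=O)OC)cc(OC)c21 | intermediate
15 | (5R,8S)-4-hydroxy-5-(hydroxymethyl)-8-[(2S)-6-methylhept-5-en-2-yl]-5,6,7,8-tetrahydronaphthalene-2-carboxylic acid | OC[C@@H]1CC[C@@H]([C@@H](C)CCC=C(C)C)c2cc(C(=O)O)cc(O)c21 | intermediate
16 | acetic (5R,8S)-4-acetoxy-5-(acetoxymethyl)-8-[(2S)-6-methylhept-5-en-2-yl]-5,6,7,8-tetrahydronaphthalene-2-carboxylic anhydride (not isolated) | CC(=O)OC[C@@H]1CC[C@@H]([C@@H](C)CCC=C(C)C)c2cc(C(=O)OC(C)=O)cc(OC(C)=O)c21 | intermediate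
17 | (5R,8S)-4-acetoxy-5-(acetoxymethyl)-8-[(2S)-6-methylhept-5-en-2-yl]-5,6,7,8-tetrahydronaphthalene-2-carboxylic acid | CC(=O)OC[C@@H]1CC[C@@H]([C@@H](C)CCC=C(C)C)c2cc(C(=O)O)cc(OC(C)=O)c21 | target

**Step count**

Total steps: 10. Longest linear sequence: 9 steps (1 to 17 through steps 1, 2 and 4 to 10); step 3 is a one-step side branch.

**Three steps most likely to fail, with fallbacks**

Step 4. The dienolate 6 could react through its alpha carbon instead of the terminal CH2, giving a branched adduct that cannot close the six-membered ring. The fallback sets out from enone 4 and brings the carboxyl group in after the annulation. Commercial Chan's diene, 1-methoxy-1,3-bis(trimethylsilyloxy)buta-1,3-diene, whose terminal-carbon addition to enones under TiCl4 is secure, gives after aqueous work-up the β-keto ester methyl 4-[(1S,2S)-2-[(2S)-6-methylhept-5-en-2-yl]-5-oxocyclohexyl]-3-oxobutanoate F1. KOtBu closes it to the triketone (4aS,5S)-8-hydroxy-5-[(2S)-6-methylhept-5-en-2-yl]-4a,5,6,7-tetrahydronaphthalene-1,3(2H,4H)-dione F2, and DDQ aromatises this to (4S)-6,8-dihydroxy-4-[(2S)-6-methylhept-5-en-2-yl]-3,4-dihydronaphthalen-1(2H)-one F3. The 6-OH, the only one not hydrogen-bonded to the ketone, is triflated selectively with PhNTf2 and K2CO3 to (8S)-4-hydroxy-8-[(2S)-6-methylhept-5-en-2-yl]-5-oxo-5,6,7,8-tetrahydronaphthalen-2-yl trifluoromethanesulfonate F4. Methoxycarbonylation (Pd(OAc)2, dppp, CO, MeOH, Et3N) then gives 10, where the route is rejoined.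

Step 5. The ketone enolate could be diverted into a 5-exo Michael or an aldol adduct, retro-Michael cleavage could return enone 4 under base, or the dehydrogenation could be unclean. The fallback sets out from silyl enol ether 7, taken before the acidic work-up of step 4, and puts the unsaturation in before the ring closure. Saegusa–Ito oxidation (Pd(OAc)2, MeCN) gives regiospecifically the enone dimethyl (2E)-2-{[(6S)-6-[(2S)-6-methylhept-5-en-2-yl]-3-oxocyclohex-1-en-1-yl]methyl}but-2-enedioate F5. DBU in toluene removes the doubly vinylogous hydrogen at C5, the extended enolate acylates at C8a on the terminal ester (vinylogous Claisen closure), and the product tautomerises directly to phenol 10. No oxidant is needed, and the route is rejoined at 10.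

Step 8. Catalyst control next to the peri methoxy group may be weak or the reaction slow, and cobalt hydride could move the alkene into the ring. The fallback sets out from tetralone 11 and fixes C1 under thermodynamic control instead. Wittig reaction with Ph3P=CHOMe (from Ph3PCH2OMe chloride and KOtBu) gives the enol ether methyl (8S)-4-methoxy-5-(methoxymethylidene)-8-[(2S)-6-methylhept-5-en-2-yl]-5,6,7,8-tetrahydronaphthalene-2-carboxylate F6. Hydrolysis with 2 M HCl in THF and equilibration with DBU give the aldehyde methyl (5R,8S)-5-formyl-4-methoxy-8-[(2S)-6-methylhept-5-en-2-yl]-5,6,7,8-tetrahydronaphthalene-2-carboxylate F7. The 5R epimer should be favoured because the formyl group sits pseudoaxial to avoid the peri methoxy group and the C4 side chain sits pseudoaxial to avoid the peri C5–H, which is the 1,4-trans arrangement; the size of this preference is an estimate. NaBH4 in MeOH at 0 °C then gives 14, where the route is rejoined.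

**Further compounds**

F1 | step 4 | methyl 4-[(1S,2S)-2-[(2S)-6-methylhept-5-en-2-yl]-5-oxocyclohexyl]-3-oxobutanoate | O=C1C[C@@H](CC(=O)CC(=O)OC)[C@H]([C@@H](C)CCC=C(C)C)CC1
F2 | step 4 | (4aS,5S)-8-hydroxy-5-[(2S)-6-methylhept-5-en-2-yl]-4a,5,6,7-tetrahydronaphthalene-1,3(2H,4H)-dione | OC1=C2C(=O)CC(=O)C[C@H]2[C@H]([C@@H](C)CCC=C(C)C)CC1
F3 | step 4 | (4S)-6,8-dihydroxy-4-[(2S)-6-methylhept-5-en-2-yl]-3,4-dihydronaphthalen-1(2H)-one | O=C1CC[C@@H]([C@@H](C)CCC=C(C)C)c2cc(O)cc(O)c21
F4 | step 4 | (8S)-4-hydroxy-8-[(2S)-6-methylhept-5-en-2-yl]-5-oxo-5,6,7,8-tetrahydronaphthalen-2-yl trifluoromethanesulfonate | O=C1CC[C@@H]([C@@H](C)CCC=C(C)C)c2cc(OS(=O)(=O)C(F)(F)F)cc(O)c21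
F5 | step 5 | dimethyl (2E)-2-{[(6S)-6-[(2S)-6-methylhept-5-en-2-yl]-3-oxocyclohex-1-en-1-yl]methyl}but-2-enedioate | O=C1C=C(C/C(C(=O)OC)=C\C(=O)OC)[C@H]([C@@H](C)CCC=C(C)C)CC1
F6 | step 8 | methyl (8S)-4-methoxy-5-(methoxymethylidene)-8-[(2S)-6-methylhept-5-en-2-yl]-5,6,7,8-tetrahydronaphthalene-2-carboxylate (E/Z mixture) | COC=C1CC[C@@H]([C@@H](C)CCC=C(C)C)c2cc(C(=O)OC)cc(OC)c21
F7 | step 8 | methyl (5R,8S)-5-formyl-4-methoxy-8-[(2S)-6-methylhept-5-en-2-yl]-5,6,7,8-tetrahydronaphthalene-2-carboxylate | O=C[C@@H]1CC[C@@H]([C@@H](C)CCC=C(C)C)c2cc(C(=O)OC)cc(OC)c21
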